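(The numbers in the tables were computed on assumed constants, and the scatter is random.)

**Examiner:** When protic impurity and starting material have finished with each other, what is left over?

**Candidate:** Whichever was charged in excess, if one impurity takes one starting material. That one-for-one is my assumption. Here are the flasks, the runs so far and the questions.

| flask | starting material | protic impurity | remark | time |
|---|---|---|---|---|
| gamma | 0.024 M (in portions, 3) | 0.030 M | run made earlier; portions every 12 s |  |
| theta | 0.12 M (in portions, 3) | 0.030 M | run made earlier; portions every 12 s |  |
| oak | 0.020 M (in portions, 3) | 0.0300 M | the portions of starting material follow each other after 12 s, the first at the start | 8.0 min |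
| ash | 0.030 M (in portions, 3) | 0.0300 M | the portions of starting material follow each other after 12 s, the first at the start | 8.0 min |
| maple | 0.040 M (in portions, 3) | 0.0300 M | the portions of starting material follow each other after 12 s, the first at the start | 8.0 min |
| larch | 0.060 M (in portions, 3) | 0.0300 M | the portions of starting material follow each other after 12 s, the first at the start | 8.0 min |
| alder | 0.10 M (in portions, 3) | 0.0300 M | the portions of starting material follow each other after 12 s, the first at the start | 8.0 min |

| run | time / min | target / % | starting material / % |
|---|---|---|---|
| gamma | 0.333 | 0.6 | 43.5 |
| gamma | 0.667 | 1.6 | 50.0 |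
| gamma | 1.50 | 2.9 | 22.3 |
| gamma | 4.00 | 1.9 | 4.9 |
| theta | 0.333 | 2.1 | 47.5 |
| theta | 0.667 | 11.5 | 62.6 |
| theta | 1.50 | 18.6 | 43.3 |
| theta | 4.00 | 14.8 | 23.4 |

(scatter of a reading: 0.5 percentage points)

* [target] at the end for oak, ash, maple, larch, alder, in this order
* the shape of the row from first to last (hardly changes / falls all the way / rises all the way / rises, then falls / falls, then rises)

- percent here means starting material units held: one target counts as two
- "hardly changes" means that all values lie within two and a half points (for a concentration: within two and a half percent of the largest)

**Examiner:** Why believe in a quench at all?

**Candidate:** Look at gamma. Its charge of 0.024 M is smaller than the 0.030 M of impurity, and at 4.00 min starting material and target together show 6.80%. The rest, 0.0224 M, has gone into something unread, and the impurity charge is larger.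

**Examiner:** Give me your number.

**Candidate:** For larch, 0.0300 M over 0.060 M gives 50.0%. I call this ratio of impurity charge to starting material charge the quench ceiling: one for one, the quench cannot take a greater share of the charge. Starting material above the ceiling is free to form target. Oak stands at 150%, so starting material is its limiting reagent, and at least 33.3% of its impurity must stay. Ash stands at 100% and maple at 75.0%.

**Examiner:** Theta has a ceiling of 25.0%, yet 61.8% is unread at 4.00 min. Is your number a yield?

**Candidate:** No. Some 36.8% of theta's charge went beyond the quench, and its target reading fell from 18.6% to 14.8%, well outside the scatter of 0.5 percentage points, so target is consumed too. I therefore commit to a direction without amounts: the ceiling drops along the row, a share above it opens at maple with 25.0% and reaches 70.0% at alder, and the row rises. Oak and ash have no share above the ceiling, so I take their target to be what escapes the quench while it runs, and I expect more of it in ash, whose charge is larger.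

The forecast gives 7.000 × 10⁻⁵ M, 2.000 × 10⁻⁴ M, 6.000 × 10⁻⁴ M, 0.0019 M and 0.0035 M, so rises all the way, and says “Below 0.03 M almost everything is quenched”.

The flask gives 9.06 × 10⁻⁵ M, 2.72 × 10⁻⁴ M, 8.40 × 10⁻⁴ M, 0.00259 M and 0.00468 M: rises all the way.

    2 starting material ⇌ target (K = 19.0 M⁻¹, k = 0.0500 M⁻¹ s⁻¹)
    starting material + protic impurity → quenched substrate (k = 1.10 M⁻¹ s⁻¹)
    starting material + target → side product (k = 0.150 M⁻¹ s⁻¹)

In larch the quench ran while protic impurity stood, 54.8% of its charge at 0.400 min and 0.218% at 4.00 min, by which time quenched substrate held 49.9%, on the ceiling of 50.0%. After that, with quenched substrate at 50.0%, starting material and target went on forming side product, counted by the starting material it holds, from 10.3% to 18.4% at 8.00 min. Alder's ceiling of 30.0% stands beside 30.0% of quenched substrate at 8.00 min, when its side product holds 42.5%.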